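The bicyclic 3,7-dioxabicyclo[3.3.0]octan-2-one is disconnected across the ring-fusion bond C1–C5 and the lactone bond O3–C4. Both bonds border C5. C1, next to the C2 carbonyl, can carry a radical, and C4, benzylic to the trioxygenated ring, can carry a cation; the key step exploits this pairing. An acyclic alpha-bromo ester whose beta-oxygen (O7) bears an (E)-cinnamyl group is closed twice in one photoredox operation. Radical 5-exo closure builds the tetrahydrofuran ring, then oxidation and ester capture build the lactone ring. C1, C4 and C5 are set from C8, the only centre installed by a reagent.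

Key step: step 8

Remark on the chemistry: all phenols are carried as benzyl ethers, and 1 and 5 are assumed purchasable in that form. Core numbering: C1 (fusion carbon next to the carbonyl), C2 (C=O), O3, C4 (bears the trioxygenated ring), C5 (fusion carbon), C6 (CH2), O7, C8 (bears the dioxygenated ring). The target is (1S,4S,5R,8S), cis-fused with both aryl groups exo.

Step 1
Reactants: 1 3',4'-bis(benzyloxy)acetophenone; 2 dimethyl carbonate
Product: 3 methyl 3-[3,4-bis(benzyloxy)phenyl]-3-oxopropanoate
Conditions: NaH (2.5 equiv), (MeO)2CO (5 equiv), THF, reflux; then aq. HCl, 0 °C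
Reagents that add atoms: none
Why: crossed Claisen condensation of the methyl ketone enolate with the non-enolisable carbonate is pulled to completion by irreversible deprotonation of the beta-keto ester formed, and aryl benzyl ethers are inert to NaH.

Step 2
Reactants: 3 methyl 3-[3,4-bis(benzyloxy)phenyl]-3-oxopropanoate
Product: 4 methyl (3S)-3-[3,4-bis(benzyloxy)phenyl]-3-hydroxypropanoate
Conditions: RuCl[(S,S)-TsDPEN](p-cymene) (1 mol%), HCO2H/Et3N (5:2), DMF, 30 °C
Reagents that add atoms: none
Why: Noyori–Ikariya asymmetric transfer hydrogenation of an aryl ketone, in which the (S,S)-ligand should deliver hydride to the face that gives the (S)-benzylic alcohol (the same sense as for acetophenone, the aryl group being placed by its CH–π contact with the cymene ligand), while the buffered formic acid medium leaves the ester and the benzyl ethers untouched.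

Step 3
Reactants: 5 3,4,5-tris(benzyloxy)benzaldehyde; 6 triethyl phosphonoacetate
Product: 7 ethyl (2E)-3-[3,4,5-tris(benzyloxy)phenyl]prop-2-enoate
Conditions: NaH (1.1 equiv), THF, 0 °C to rt
Reagents that add atoms: none
Why: Horner–Wadsworth–Emmons olefination of an aromatic aldehyde with a stabilised phosphonate anion is reliably E-selective.

Step 4
Reactants: 7 ethyl (2E)-3-[3,4,5-tris(benzyloxy)phenyl]prop-2-enoate
Product: 8 (2E)-3-[3,4,5-tris(benzyloxy)phenyl]prop-2-en-1-ol
Conditions: i-Bu2AlH (2.5 equiv), CH2Cl2, −78 to 0 °C; aq. potassium sodium tartrate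
Reagents that add atoms: none
Why: 1,2-reduction of the conjugated ester by the electrophilic aluminium hydride gives the allylic alcohol without touching the alkene, so the E geometry is kept.

Step 5
Reactants: 8 (2E)-3-[3,4,5-tris(benzyloxy)phenyl]prop-2-en-1-ol
Product: 9 tert-butyl (2E)-3-[3,4,5-tris(benzyloxy)phenyl]prop-2-en-1-yl carbonate
Conditions: Boc2O (1.5 equiv), n-Bu4NHSO4 (10 mol%), 30% aq. NaOH, CH2Cl2, 0 °C to rt
Reagents that add atoms: di-tert-butyl dicarbonate, CC(C)(C)OC(=O)OC(=O)OC(C)(C)C
Why: phase-transfer O-acylation of the primary allylic alcohol by the dicarbonate gives the mixed carbonate, whose bulky tert-butyl group protects it from hydrolysis in the two-phase medium.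

Step 6
Reactants: 4 methyl (3S)-3-[3,4-bis(benzyloxy)phenyl]-3-hydroxypropanoate; 9 tert-butyl (2E)-3-[3,4,5-tris(benzyloxy)phenyl]prop-2-en-1-yl carbonate
Product: 10 methyl (3S)-3-[3,4-bis(benzyloxy)phenyl]-3-{[(2E)-3-(3,4,5-tris(benzyloxy)phenyl)prop-2-en-1-yl]oxy}propanoate
Conditions: Pd2(dba)3 (2.5 mol%), dppb (10 mol%), 9 (1.5 equiv), THF, 60 °C, argon
Reagents that add atoms: none
Why: decarboxylative allylic etherification of the Tsuji–Trost type, in which zerovalent palladium ionises the carbonate, the tert-butoxide released with CO2 deprotonates the hydroxyl of 4 and the resulting alkoxide attacks the aryl-substituted π-allyl palladium complex at its unsubstituted terminus to give the linear E ether, so that no stoichiometric base is present to trigger retro-aldol cleavage or elimination and the C–O bond at the stereocentre (the future C8) is never broken.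

Step 7
Reactants: 10 methyl (3S)-3-[3,4-bis(benzyloxy)phenyl]-3-{[(2E)-3-(3,4,5-tris(benzyloxy)phenyl)prop-2-en-1-yl]oxy}propanoate
Product: 12 methyl (2RS,3R)-2-bromo-3-[3,4-bis(benzyloxy)phenyl]-3-{[(2E)-3-(3,4,5-tris(benzyloxy)phenyl)prop-2-en-1-yl]oxy}propanoate, via silyl ketene acetal 11 (not isolated)
Conditions: LiN(i-Pr)2 (1.15 equiv) added to 10 and Me3SiCl (3 equiv), THF, −78 °C; then NBS (1.2 equiv), THF, −78 °C; aq. NaHCO3
Reagents that add atoms: N-bromosuccinimide, O=C1CCC(=O)N1Br; chlorotrimethylsilane, C[Si](C)(C)Cl (its silyl group is carried only in 11)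
Why: internal-quench enolisation silylates the ester enolate as it forms, which forestalls E1cB loss of the cinnamyloxy group, and electrophilic alpha-bromination of the silyl ketene acetal by NBS then gives the bromo ester as both C2 epimers, which is acceptable because this carbon becomes a planar radical, while the benzylic centre is untouched and changes descriptor from S to R only because CHBr now outranks the aryl group.

Step 8
Reactants: 12 methyl (2RS,3R)-2-bromo-3-[3,4-bis(benzyloxy)phenyl]-3-{[(2E)-3-(3,4,5-tris(benzyloxy)phenyl)prop-2-en-1-yl]oxy}propanoate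
Product: 14 (1S,4S,5R,8S)-8-[3,4-bis(benzyloxy)phenyl]-4-[3,4,5-tris(benzyloxy)phenyl]-3,7-dioxabicyclo[3.3.0]octan-2-one, via O-methyl lactonium bromide 13 (not isolated)
Conditions: fac-Ir(ppy)3 (1 mol%), blue LEDs (450 nm), dry degassed MeCN (0.02 M), 25 °C
Reagents that add atoms: none
Why: The excited state of fac-Ir(ppy)3 transfers an electron to the C1–Br bond, the ester-stabilised C1 radical adds to C5 of the cinnamyl alkene, the C4 benzylic radical so formed is oxidised by the tetravalent iridium species (which returns the trivalent catalyst), the C4 cation is trapped by the carbonyl oxygen of the neighbouring ester to give lactonium bromide 13, and bromide strips its O-methyl group as bromomethane, so the sequence is redox-neutral and needs no additive. The closest known reaction types are the photoredox carbolactonization of styrenes with alpha-bromo esters and the atom-transfer or oxidative 5-exo radical cyclizations of alpha-halo esters and malonates that finish by lactonization at the gamma-carbon. The tetrahydrofuran ring (C1, C5, C6, O7, C8) closes by radical 5-exo-trig attack that forms C1–C5, and the lactone ring (C1, C2, O3, C4, C5) closes by ionic five-membered capture of the trigonal C4 cation by the ester carbonyl oxygen that forms O3–C4. C1 and C5 are set in a chair-like 5-exo transition state in which the C8 aryl group is pseudo-equatorial, so that the C1 ester ends trans to that aryl group and cis to the C5 side chain (the cis ring fusion), while C4 is set when the planar cation closes with its aryl group on the convex face, which is also the thermodynamically preferred exo arrangement if the benzylic lactonium ion reopens. The step needs 5-exo rather than 6-endo attack, secured by the aryl group on the alkene terminus that makes the 5-exo radical benzylic, diastereocontrol relative to C8, secured by that single pseudo-equatorial substituent, and radical–polar crossover faster than hydrogen abstraction or dimerisation, secured by the oxidisable trialkoxybenzyl radical and the absence of any hydrogen donor or reductant. The epimer ratio at the bromine-bearing carbon and any E/Z isomerisation of the alkene by energy transfer are without consequence because C1 and C4 both pass through planar intermediates, and only the isomer with ester and side chain cis can lactonise.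

Step 9
Reactants: 14 (1S,4S,5R,8S)-8-[3,4-bis(benzyloxy)phenyl]-4-[3,4,5-tris(benzyloxy)phenyl]-3,7-dioxabicyclo[3.3.0]octan-2-one
Product: 15 (1S,4S,5R,8S)-8-(3,4-dihydroxyphenyl)-4-(3,4,5-trihydroxyphenyl)-3,7-dioxabicyclo[3.3.0]octan-2-one (target CNP0290035.1)
Conditions: H2 (1 atm, gas burette), 10% Pd/C (5 mol% Pd), degassed EtOAc/THF (1:1), 20 °C, stopped at 5 equiv uptake; filtered under argon
Reagents that add atoms: none
Why: heterogeneous palladium-catalysed hydrogenolysis cleaves aryl benzyl ethers much faster than the hindered secondary benzylic C4–O3 and C8–O7 ring bonds in a neutral aprotic medium, so stopping at the calculated uptake should free the five phenols without touching any stereocentre.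

Compound list
1 | 3',4'-bis(benzyloxy)acetophenone | CC(=O)c1ccc(OCc2ccccc2)c(OCc2ccccc2)c1 | starting material
2 | dimethyl carbonate | COC(=O)OC | starting material
3 | methyl 3-[3,4-bis(benzyloxy)phenyl]-3-oxopropanoate | COC(=O)CC(=O)c1ccc(OCc2ccccc2)c(OCc2ccccc2)c1 | intermediate
4 | methyl (3S)-3-[3,4-bis(benzyloxy)phenyl]-3-hydroxypropanoate | COC(=O)C[C@H](O)c1ccc(OCc2ccccc2)c(OCc2ccccc2)c1 | intermediate
5 | 3,4,5-tris(benzyloxy)benzaldehyde | O=Cc1cc(OCc2ccccc2)c(OCc2ccccc2)c(OCc2ccccc2)c1 | starting material
6 | triethyl phosphonoacetate | CCOC(=O)CP(=O)(OCC)OCC | starting material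
7 | ethyl (2E)-3-[3,4,5-tris(benzyloxy)phenyl]prop-2-enoate | CCOC(=O)/C=C/c1cc(OCc2ccccc2)c(OCc2ccccc2)c(OCc2ccccc2)c1 | intermediate
8 | (2E)-3-[3,4,5-tris(benzyloxy)phenyl]prop-2-en-1-ol | OC/C=C/c1cc(OCc2ccccc2)c(OCc2ccccc2)c(OCc2ccccc2)c1 | intermediate
9 | tert-butyl (2E)-3-[3,4,5-tris(benzyloxy)phenyl]prop-2-en-1-yl carbonate | CC(C)(C)OC(=O)OC/C=C/c1cc(OCc2ccccc2)c(OCc2ccccc2)c(OCc2ccccc2)c1 | intermediate
10 | methyl (3S)-3-[3,4-bis(benzyloxy)phenyl]-3-{[(2E)-3-(3,4,5-tris(benzyloxy)phenyl)prop-2-en-1-yl]oxy}propanoate | COC(=O)C[C@H](OC/C=C/c1cc(OCc2ccccc2)c(OCc2ccccc2)c(OCc2ccccc2)c1)c1ccc(OCc2ccccc2)c(OCc2ccccc2)c1 | intermediate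
11 | methyl trimethylsilyl ketene acetal of 10, (3S), mixture of ketene acetal geometries | COC(O[Si](C)(C)C)=C[C@H](OC/C=C/c1cc(OCc2ccccc2)c(OCc2ccccc2)c(OCc2ccccc2)c1)c1ccc(OCc2ccccc2)c(OCc2ccccc2)c1 | intermediate (not isolated)
12 | methyl (2RS,3R)-2-bromo-3-[3,4-bis(benzyloxy)phenyl]-3-{[(2E)-3-(3,4,5-tris(benzyloxy)phenyl)prop-2-en-1-yl]oxy}propanoate, both C2 epimers | COC(=O)C(Br)[C@H](OC/C=C/c1cc(OCc2ccccc2)c(OCc2ccccc2)c(OCc2ccccc2)c1)c1ccc(OCc2ccccc2)c(OCc2ccccc2)c1 | intermediate
13 | O-methyl lactonium bromide: (1S,4S,5R,8S)-2-methoxy-8-[3,4-bis(benzyloxy)phenyl]-4-[3,4,5-tris(benzyloxy)phenyl]-3,7-dioxabicyclo[3.3.0]oct-2-en-3-ium bromide | C[O+]=C1O[C@H](c2cc(OCc3ccccc3)c(OCc3ccccc3)c(OCc3ccccc3)c2)[C@H]2CO[C@H](c3ccc(OCc4ccccc4)c(OCc4ccccc4)c3)[C@@H]12.[Br-] | intermediate (not isolated)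
14 | (1S,4S,5R,8S)-8-[3,4-bis(benzyloxy)phenyl]-4-[3,4,5-tris(benzyloxy)phenyl]-3,7-dioxabicyclo[3.3.0]octan-2-one | O=C1O[C@H](c2cc(OCc3ccccc3)c(OCc3ccccc3)c(OCc3ccccc3)c2)[C@H]2CO[C@H](c3ccc(OCc4ccccc4)c(OCc4ccccc4)c3)[C@@H]12 | intermediate
15 | (1S,4S,5R,8S)-8-(3,4-dihydroxyphenyl)-4-(3,4,5-trihydroxyphenyl)-3,7-dioxabicyclo[3.3.0]octan-2-one | O=C1O[C@H](c2cc(O)c(O)c(O)c2)[C@H]2CO[C@H](c3ccc(O)c(O)c3)[C@@H]12 | target

Total step count: 9. Longest linear sequence: 7 steps (5 to 15 through steps 3, 4, 5, 6, 7, 8 and 9).

Steps most likely to fail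

Step 8. The cyclised benzylic radical may be intercepted by hydrogen abstraction or dimerisation before it is oxidised. The cation may lose a proton to a styrene instead of being trapped. Part of the material may close to the 3,4-trans tetrahydrofuran, which cannot lactonise. Triplet energy transfer from the catalyst to the styrene may waste the excited state. The fallback replaces photochemical electron transfer by thermal inner-sphere halogen transfer and runs the lactonisation as a separate ionic operation. It sets out from 12: copper-catalysed bromine-atom-transfer radical cyclisation (CuBr 10 mol%, tris(2-pyridylmethyl)amine 10 mol%, 1,2-dichloroethane, 60 °C) should give the cyclised benzylic bromide methyl (2S,3S,4R)-2-[3,4-bis(benzyloxy)phenyl]-4-{bromo[3,4,5-tris(benzyloxy)phenyl]methyl}oxolane-3-carboxylate F1, with the same chair-controlled 2,3-trans-3,4-cis arrangement. Warming F1 in MeCN (70 °C, n-Bu4NBr cat.) should ionise the benzylic bromide, close the lactone through the ester carbonyl and expel bromomethane. The route is rejoined at 14.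

Step 6. Attack of the hindered secondary benzylic alkoxide on the π-allyl complex may be slow, so the carbonate is consumed by tert-butoxide. The alkoxide of 4 may undergo retro-aldol cleavage or elimination. Attack at the benzylic allyl terminus would give the branched ether. The fallback is a silver-assisted alkylation in place of π-allyl palladium chemistry. It sets out from 8: PBr3 (0.4 equiv), Et2O, 0 °C should give (2E)-1-bromo-3-[3,4,5-tris(benzyloxy)phenyl]prop-2-ene F2. F2 (1.5 equiv) with 4, Ag2O (1.5 equiv) and 4 Å molecular sieves in CH2Cl2 in the dark at rt should give the ether under essentially neutral conditions. The route is rejoined at 10, and 9 is bypassed.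

Step 9. Once the phenols are free, hydrogenolysis may continue into the benzylic C4–O3 lactone bond or the C8–O7 ether bond. Debenzylation may also stall at partly protected stages, and the pyrogallol ring may oxidise in air during filtration. The fallback is a non-reductive Lewis-acid debenzylation. It sets out from 14: BCl3 (8 equiv), pentamethylbenzene (10 equiv) as benzyl-cation scavenger, CH2Cl2, −78 °C, then MeOH quench under argon. It arrives directly at 15 and no new compound lies on the way (F0). Any transient ionisation at C4 or C8 is expected to reclose to the same exo,exo isomer, which is the thermodynamically preferred one.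

Further compounds
F1 | step 8 | methyl (2S,3S,4R)-2-[3,4-bis(benzyloxy)phenyl]-4-{bromo[3,4,5-tris(benzyloxy)phenyl]methyl}oxolane-3-carboxylate, both epimers at CHBr | COC(=O)[C@@H]1[C@@H](c2ccc(OCc3ccccc3)c(OCc3ccccc3)c2)OC[C@@H]1C(Br)c1cc(OCc2ccccc2)c(OCc2ccccc2)c(OCc2ccccc2)c1
F2 | step 6 | (2E)-1-bromo-3-[3,4,5-tris(benzyloxy)phenyl]prop-2-ene | BrC/C=C/c1cc(OCc2ccccc2)c(OCc2ccccc2)c(OCc2ccccc2)c1
F0 | step 9 | none | none
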